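## Structural features

The target is a resveratrol trimer built on a central benzene ring C, numbered here as position 1 (bears the methylene Cb), 2 (bears Cf), 3 and 5 (oxygen-bearing), 4 (the only CH) and 6 (bears Cc). Two 2,3-dihydrofurans are fused to it, O–Cd–Cc on positions 5/6 and O–Ce–Cf on positions 3/2, with 4-hydroxyphenyl rings E on Cd and F on Ce, and Cc carries a free 3,5-dihydroxyphenyl ring D. Cf carries the resorcinol ring B, whose ortho carbon is tied back through Ca (bearing 4-hydroxyphenyl ring G) and Cb to position 1, which closes a dibenzo-fused seven-membered carbocycle. Cc/Cd are adjacent, trans and (R,R); Ce/Cf are adjacent, trans and (S,S); Ca is (S), with its hydrogen on the face of the seven-membered ring opposite to the hydrogen on Cf, so ring G is pseudo-equatorial and points away from ring C. The two dihydrobenzofurans are mirror images across the axis through positions 1 and 4, so a bis-dihydrobenzofuran with identical rings B and D and no Ca–ring B bond would be meso; the absolute configuration therefore depends on which resorcinol ring is joined to Ca. The fragile groups are the seven phenols, the doubly benzylic methines, and the benzylic aryl-ether bonds Cd–O and Ce–O, which ionise under acid to 4-oxybenzyl cations. The real difficulty is two remote stereo-pairs of opposite sense plus the isolated Ca, on a crowded pentasubstituted ring C, with rings B and D needing to be told apart. The key step uses the O–C5=C6–Cc array of ring C (an ortho-quinone methide), into which Cd is inserted as a one-carbon unit between the phenol oxygen and Cc.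

## Logic of the disconnections

**42 ⇒ 41 ⇒ 40.** Only O–CH3 and O–SO2Ar bonds are cut. All seven phenols stay masked to the end. Ring D carries sulfonates and the other rings carry methyl ethers: sulfonates deactivate ring D, which is what lets 40 be made as one enantiomer (next paragraph). The forward demand is base cleavage of the sulfonates before Lewis-acid demethylation, so that no free polyphenol meets hot base.

**40 ⇒ 38.** The Ca–ring B bond is cut, leaving a 4-methoxystyryl group on position 1. This removes the seven-membered ring and the Ca stereocentre in one move. The forward step is a cationic ring closure, which must choose ring B over ring D and set Ca relative to Cf. The first is secured by the sulfonates on ring D, the second by the preference of ring G for the outward, pseudo-equatorial position.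

**38 ⇒ 36 + 37, 36 ⇒ 35 ⇒ 34.** The Ca=Cb double bond is cut, then the oxidation level of the one-carbon arm on position 1 is adjusted. This splits off the third C14 unit as a commercial C8 reagent. The forward demand is modest: the olefin geometry is irrelevant because the alkene is consumed in the ring closure.

**34 ⇒ 25 + 30, 25 ⇒ 23 ⇒ 20 + 21.** The Cf–Ce and Ce–O bonds are cut (second [4+1]), then the C2–Cf bond. This repeats the key step with the enantiomeric sulfonium salt and brings ring B in as an intact aldehyde. The forward demands are ortho-selective hydroxyalkylation at the crowded position 2 and reagent control by the thiolane over the remote centres Cc and Cd.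

**20 ⇒ 19.** One O–benzyl bond. The benzyl ether keeps the position-3 oxygen silent during the first annulation and releases it as the nucleophile and directing group for the second.

**19 ⇒ 9 + 15 (key).** The Cc–Cd and Cd–O bonds are cut. This removes one ring and two stereocentres and divides the ring into a ring C/ring D carbinol derivative and a 4-methoxybenzyl unit. Three design points follow from the forward demand:
- The free carbinol 7 is a poor precursor under carbonate, because hydroxide does not leave. Its hydroxyl is exchanged for sulfinate in 9; skeleton and disconnection are unchanged.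
- The sulfonium salt is used as its tetrafluoroborate 15, not the bromide 14. Bromide would dealkylate the labile 4-methoxybenzyl sulfonium and release an O-alkylating agent.
- On the ylide model stated below, the (2R,5R) salt is the one that gives the (2R,3R) ring; the (2S,5S) salt 30 serves the second ring.

**9 ⇒ 7 ⇒ 3 + 5; 5 ⇒ 4; 3 ⇒ 2 ⇒ 1.** The C6–Cc bond and the protecting-group bonds are cut. This reaches two commercial phenols. The forward demand is ortho-hydroxyalkylation next to the silyloxymethyl arm and para to the benzyloxy group.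

**15 ⇒ 12 + 13, 12 ⇒ 11 ⇒ 10; 30 ⇒ 28 + 13, 28 ⇒ 27 ⇒ 26.** The S–benzyl and two S–C ring bonds are cut. Both enantiomers of the C2-symmetric thiolane come from the commercial enantiomeric hexanediols by double inversion.

## Other disconnections considered

Alternative 1: The cut is the Ca–Cb bond, made as a double bond in dibenzosuberene A1 by extrusion of SO2 from the eight-membered dibenzo-fused sulfone A2 (halogenation alpha to sulfur, episulfone, loss of SO2), followed by hydrogenation.
- In favour: the union through sulfur is regiospecific and Ca is tied to ring B from the start. The question of which resorcinol ring joins Ca never arises, so no deactivating groups on ring D are needed. No carbocation is generated near the acid-labile Cd–O and Ce–O bonds. On both points this alternative is better than the chosen plan.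
- Against: Ca is created only afterwards, by hydrogenating a triaryl-substituted cyclic alkene. Delivery of hydrogen to the exposed face would push ring G toward the inner face, which may be the epimer of the target. Benzylic C–O hydrogenolysis is a further risk, and the ring-B fragment carrying a benzylic thiol at Ca must be built separately.
- Comparison: structurally both plans use the same one-carbon handle on position 1 and are compatible with step 9 upstream (equal). Mechanistically the chosen plan forms Ca–ring B and sets Ca in the same event under conformational control, whereas here Ca is left to a separate, less predictable reduction. Step count is similar: the alternative saves the two sulfonate steps but spends them on the thiol fragment and the sulfur oxidation.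

Alternative 2: The cut is two bonds of ring B. The keto acrylate A4 (acetonyl arm on Ca, acrylate on Cf) is treated with alkoxide: 7-exo Michael addition through the methylene carbon, then Claisen closure, gives the cyclohexane-1,3-dione A3, which is later aromatised.
- In favour: ring B does not exist until the seven-membered ring is closed, so there is again no competition between two resorcinol rings (equal to alternative 1, better than the chosen plan). Ca can be installed earlier as an ordinary stereocentre under catalyst control, which the chosen plan cannot offer (better). One operation closes two rings.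
- Against: in A4 the hydrogen on Cf is both benzylic and gamma to the ester. Alkoxide can epimerise Cf or trigger E1cB loss of the phenoxide on Ce, opening the second dihydrobenzofuran. The dione A3 needs an oxidative aromatisation that the electron-rich rest must survive. The second annulation would run on a vinylogous quinone methide with a competing remote addition site.
- Comparison: structurally it replaces the intact aldehyde 21 by a de novo ring. Mechanistically it is anionic where the chosen plan is cationic, which trades acid lability for base lability at Ce/Cf. It is several steps longer.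

Alternative 3: The cut is the ring C–Cc bond, formed by oxidative 1,2-aryl shift in the flavanone A6 (from naringenin A7 by position-selective benzylation, triflation and methylation) with a hypervalent iodine oxidant in acidic orthoformate, giving the trans ester A5.
- In favour: A7 supplies ring C, ring E, Cd and the oxygen pattern in one cheap compound. Its two ring-C phenols are differentiated by the hydrogen bond to the carbonyl, which is better than the statistical step 2 and the ortho-selectivity question of step 4. The trans relationship arises in the contraction, and the triflate is a ready handle on position 1.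
- Against: natural A7 is (2S), which maps onto (S) at the oxygen-bearing carbon, whereas Cd is (R). A6 would therefore be needed in the unnatural series, and flavanones racemise through the ring-opened chalcone. A5 carries an ester on Cc where ring D must stand; replacing it by a 3,5-dioxygenated aryl group with retention costs several steps. The beta-aryloxy ester can also open by retro-oxa-Michael reaction under base and scramble Cd.
- Comparison: structurally it reaches the same ring as step 9 but without ring D. Mechanistically it relies on a pooled stereocentre of the wrong hand, where the chosen plan sets both centres by reagent control. It is shorter to A5 than the chosen route is to 19 (a point in its favour) but longer to a ring-D-bearing equivalent of 19.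

Key step: step 9

**Assumption (sense of induction):** the thiolanium ylide is taken to react as in its benzylidene transfers to aldehydes (aryl syn to the sulfur lone pair, attack on the face remote from the methyl group cis to the benzylidene substituent); on this model the (2R,5R) salt 15 gives the (2R,3R) ring and the (2S,5S) salt 30 the (2S,3S) ring, and if the sense were the reverse, 15 and 30 simply change places.

## Route

Step 1
Reactants: 1 3,5-dihydroxybenzyl alcohol
Product: 2 5-{[(tert-butyldimethylsilyl)oxy]methyl}benzene-1,3-diol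
Conditions: TBSCl (1.05 equiv), imidazole, DMF, 0 °C
Reagents that add atoms: tert-butyldimethylsilyl chloride, CC(C)(C)[Si](C)(C)Cl
Why: Selective O-silylation; the primary benzylic alcohol is silylated faster than the phenols with imidazole at low temperature.

Step 2
Reactants: 2 5-{[(tert-butyldimethylsilyl)oxy]methyl}benzene-1,3-diol
Product: 3 3-(benzyloxy)-5-{[(tert-butyldimethylsilyl)oxy]methyl}phenol
Conditions: BnBr (1.0 equiv), K2CO3, acetone, reflux
Reagents that add atoms: benzyl bromide, BrCc1ccccc1
Why: Williamson etherification of one of two equivalent phenols; the mixture is statistical, the mono-ether is separated and unreacted 2 is recycled.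

Step 3
Reactants: 4 3,5-dihydroxybenzaldehyde
Product: 5 5-formyl-1,3-phenylene bis(4-methylbenzenesulfonate)
Conditions: TsCl (2.2 equiv), Et3N, DMAP (cat.), CH2Cl2, 0 °C to rt
Reagents that add atoms: 4-methylbenzenesulfonyl chloride, Cc1ccc(S(=O)(=O)Cl)cc1
Why: O-sulfonylation of both phenols; the sulfonates are chosen as spectator groups for ring D because they deactivate it toward electrophiles, which later reserves the cationic ring closure for ring B.

Step 4
Reactants: 3 3-(benzyloxy)-5-{[(tert-butyldimethylsilyl)oxy]methyl}phenol; 5 5-formyl-1,3-phenylene bis(4-methylbenzenesulfonate)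
Product: 7 racemic 5-{[4-(benzyloxy)-2-{[(tert-butyldimethylsilyl)oxy]methyl}-6-hydroxyphenyl](hydroxy)methyl}-1,3-phenylene bis(4-methylbenzenesulfonate), via bromomagnesium phenoxide 6 (not isolated)
Conditions: EtMgBr (1.0 equiv), Et2O, 0 °C; solvent changed to toluene; 5 (1.1 equiv), rt; aq. NH4Cl
Reagents that add atoms: none
Why: Ortho-specific hydroxyalkylation of a magnesium phenoxide by an aromatic aldehyde through a six-membered chelate in a non-coordinating solvent; of the two ortho sites the one para to the benzyloxy group and next to the silyloxymethyl arm is the more nucleophilic, as in electrophilic substitution of 5-alkylresorcinol monoethers. The carbinol centre is racemic, which is immaterial because it becomes sp2 in step 9.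

Step 5
Reactants: 7 racemic 5-{[4-(benzyloxy)-2-{[(tert-butyldimethylsilyl)oxy]methyl}-6-hydroxyphenyl](hydroxy)methyl}-1,3-phenylene bis(4-methylbenzenesulfonate)
Product: 9 racemic 5-{[4-(benzyloxy)-2-{[(tert-butyldimethylsilyl)oxy]methyl}-6-hydroxyphenyl](4-methylbenzenesulfonyl)methyl}-1,3-phenylene bis(4-methylbenzenesulfonate), via benzhydryl cation 8 (not isolated)
Conditions: p-TolSO2H (1.5 equiv), CH2Cl2, 0 °C to rt
Reagents that add atoms: 4-methylbenzenesulfinic acid, Cc1ccc(S(=O)O)cc1
Why: Known exchange of an ortho-hydroxybenzhydrol into its sulfone: the sulfinic acid protonates the oxygen-activated carbinol, water leaves to give the ortho-hydroxybenzhydryl cation 8, and sulfinate captures this cation through sulfur. It installs a leaving group that carbonate can expel, which the hydroxyl of 7 is not.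

Step 6
Reactants: 10 (2S,5S)-hexane-2,5-diol
Product: 11 (2S,5S)-hexane-2,5-diyl dimethanesulfonate
Conditions: MsCl (2.4 equiv), Et3N, CH2Cl2, -10 °C
Reagents that add atoms: methanesulfonyl chloride, CS(=O)(=O)Cl
Why: O-sulfonylation of both secondary alcohols; the stereocentres are not touched.

Step 7
Reactants: 11 (2S,5S)-hexane-2,5-diyl dimethanesulfonate
Product: 12 (2R,5R)-2,5-dimethylthiolane
Conditions: Na2S·9H2O, DMSO, rt
Reagents that add atoms: sodium sulfide, [Na+].[Na+].[S-2]
Why: Double SN2 displacement by sulfide with inversion at both carbons closes the thiolane, so the (S,S) dimesylate gives the (R,R) C2-symmetric sulfide.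

Step 8
Reactants: 12 (2R,5R)-2,5-dimethylthiolane; 13 4-methoxybenzyl bromide
Product: 15 (2R,5R)-1-(4-methoxybenzyl)-2,5-dimethylthiolan-1-ium tetrafluoroborate, via sulfonium bromide 14 (not isolated)
Conditions: acetone, rt; then NaBF4, H2O/CH2Cl2
Reagents that add atoms: sodium tetrafluoroborate, [Na+].F[B-](F)(F)F
Why: S-alkylation (SN2) followed by anion metathesis; the non-nucleophilic counter-ion stops bromide from reversing the alkylation of this labile 4-methoxybenzyl sulfonium. C2 symmetry means sulfur is not a stereocentre, so a single salt results.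

Step 9
Reactants: 9 racemic 5-{[4-(benzyloxy)-2-{[(tert-butyldimethylsilyl)oxy]methyl}-6-hydroxyphenyl](4-methylbenzenesulfonyl)methyl}-1,3-phenylene bis(4-methylbenzenesulfonate); 15 (2R,5R)-1-(4-methoxybenzyl)-2,5-dimethylthiolan-1-ium tetrafluoroborate
Product: 19 5-[(2R,3R)-6-(benzyloxy)-4-{[(tert-butyldimethylsilyl)oxy]methyl}-2-(4-methoxyphenyl)-2,3-dihydro-1-benzofuran-3-yl]-1,3-phenylene bis(4-methylbenzenesulfonate), via quinone methide 16 (not isolated), via ylide 17 (not isolated), via betaine 18 (not isolated)
Conditions: Cs2CO3 (3 equiv), CH2Cl2/MeCN, -20 °C to rt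
Reagents that add atoms: none
Why: Cs2CO3 deprotonates the phenol of 9 and p-toluenesulfinate is expelled (E1cB) to give the Z-configured quinone methide 16, while the same base converts 15 into the semistabilised ylide 17. The ylide carbon adds in 1,4-fashion to the methide carbon Cc, which restores the aromaticity of ring C and gives betaine 18, and the phenoxide oxygen then displaces the thiolane at Cd with inversion in a 5-exo-tet closure, the only ring formed. The closest known reaction type is the [4+1] annulation of sulfone-derived ortho-quinone methides with sulfonium ylides under carbonate, combined with the stereochemical logic of chiral-sulfide benzylidene transfer to aldehydes. Cd is set by the thiolane: its C2 symmetry leaves sulfur non-stereogenic and makes both ylide rotamers equivalent, the aryl group lies syn to the sulfur lone pair, and the methyl group cis to the benzylidene substituent shields one face of the ylide carbon. Cc is set relative to Cd by the anti arrangement of the two aryl groups in the addition and in the anti-periplanar displacement, which gives the trans ring; because the addition is driven by rearomatisation it is not expected to revert, so both centres come from reagent control. The step needs chemoselectivity for C–C bond formation over transfer of the 4-methoxybenzyl group to phenoxide oxygen, which the fast loss of sulfinate and the non-nucleophilic BF4 counter-ion should secure, and site selectivity, which is automatic because Cc is the only electrophilic carbon of 16. The sulfonates on ring D make 16 more electrophilic and are inert to carbonate, as are the silyl and benzyl ethers.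

Step 10
Reactants: 19 5-[(2R,3R)-6-(benzyloxy)-4-{[(tert-butyldimethylsilyl)oxy]methyl}-2-(4-methoxyphenyl)-2,3-dihydro-1-benzofuran-3-yl]-1,3-phenylene bis(4-methylbenzenesulfonate)
Product: 20 5-[(2R,3R)-4-{[(tert-butyldimethylsilyl)oxy]methyl}-6-hydroxy-2-(4-methoxyphenyl)-2,3-dihydro-1-benzofuran-3-yl]-1,3-phenylene bis(4-methylbenzenesulfonate)
Conditions: H2 (1 atm), Pd/C (10%), EtOAc, rt
Reagents that add atoms: none
Why: Hydrogenolysis of the O-benzyl aryl ether; under neutral aprotic conditions with monitoring, the silyl ether, the aryl sulfonates and the slower-reacting cyclic benzylic C–O bond should be spared.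

Step 11
Reactants: 20 5-[(2R,3R)-4-{[(tert-butyldimethylsilyl)oxy]methyl}-6-hydroxy-2-(4-methoxyphenyl)-2,3-dihydro-1-benzofuran-3-yl]-1,3-phenylene bis(4-methylbenzenesulfonate); 21 3,5-dimethoxybenzaldehyde
Product: 23 5-[(2R,3R)-4-{[(tert-butyldimethylsilyl)oxy]methyl}-5-[(3,5-dimethoxyphenyl)(hydroxy)methyl]-6-hydroxy-2-(4-methoxyphenyl)-2,3-dihydro-1-benzofuran-3-yl]-1,3-phenylene bis(4-methylbenzenesulfonate) as both carbinol epimers, via bromomagnesium phenoxide 22 (not isolated)
Conditions: EtMgBr (1.0 equiv), Et2O, 0 °C; solvent changed to toluene; 21 (1.5 equiv), rt to 40 °C; aq. NH4Cl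
Reagents that add atoms: none
Why: The same chelate-controlled ortho-hydroxyalkylation as in step 4; position 2 of ring C is ortho to the phenoxide and para to the furan oxygen, whereas position 4 lies between two oxygens and is the less reactive ortho site in this reaction type. The carbinol epimers converge in step 16.

Step 12
Reactants: 23 the carbinol epimers from step 11
Product: 25 5-[(2R,3R)-4-{[(tert-butyldimethylsilyl)oxy]methyl}-5-[(3,5-dimethoxyphenyl)(4-methylbenzenesulfonyl)methyl]-6-hydroxy-2-(4-methoxyphenyl)-2,3-dihydro-1-benzofuran-3-yl]-1,3-phenylene bis(4-methylbenzenesulfonate) as both epimers, via benzhydryl cation 24 (not isolated)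
Conditions: p-TolSO2H (1.5 equiv), CH2Cl2, 0 °C to rt
Reagents that add atoms: 4-methylbenzenesulfinic acid, Cc1ccc(S(=O)O)cc1
Why: The same carbinol-to-sulfone exchange as step 5, through the ortho-hydroxybenzhydryl cation 24 and its capture by sulfinate at sulfur; the doubly oxygen-activated benzhydrol ionises far more readily than the cyclic benzylic ether already present.

Step 13
Reactants: 26 (2R,5R)-hexane-2,5-diol
Product: 27 (2R,5R)-hexane-2,5-diyl dimethanesulfonate
Conditions: MsCl (2.4 equiv), Et3N, CH2Cl2, -10 °C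
Reagents that add atoms: methanesulfonyl chloride, CS(=O)(=O)Cl
Why: As step 6, in the enantiomeric series.

Step 14
Reactants: 27 (2R,5R)-hexane-2,5-diyl dimethanesulfonate
Product: 28 (2S,5S)-2,5-dimethylthiolane
Conditions: Na2S·9H2O, DMSO, rt
Reagents that add atoms: sodium sulfide, [Na+].[Na+].[S-2]
Why: As step 7; double inversion gives the (S,S) sulfide.

Step 15
Reactants: 28 (2S,5S)-2,5-dimethylthiolane; 13 4-methoxybenzyl bromide
Product: 30 (2S,5S)-1-(4-methoxybenzyl)-2,5-dimethylthiolan-1-ium tetrafluoroborate, via sulfonium bromide 29 (not isolated)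
Conditions: acetone, rt; then NaBF4, H2O/CH2Cl2
Reagents that add atoms: sodium tetrafluoroborate, [Na+].F[B-](F)(F)F
Why: As step 8.

Step 16
Reactants: 25 the sulfone epimers from step 12; 30 (2S,5S)-1-(4-methoxybenzyl)-2,5-dimethylthiolan-1-ium tetrafluoroborate
Product: 34 5-[(2R,3R,5S,6S)-4-{[(tert-butyldimethylsilyl)oxy]methyl}-5-(3,5-dimethoxyphenyl)-2,6-bis(4-methoxyphenyl)-2,3,5,6-tetrahydrobenzo[1,2-b:5,4-b']difuran-3-yl]-1,3-phenylene bis(4-methylbenzenesulfonate), via quinone methide 31 (not isolated), via ylide 32 (not isolated), via betaine 33 (not isolated)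
Conditions: Cs2CO3 (3 equiv), CH2Cl2/MeCN, -20 °C to rt
Reagents that add atoms: none
Why: The same [4+1] annulation as step 9 (E1cB to 31, 1,4-addition of 32 at Cf, 5-exo-tet closure of betaine 33 at Ce with inversion); the enantiomeric thiolane sets Ce as (S) and, through the trans closure, Cf as (S). Cc and Cd are five and six bonds from the methide carbon, so reagent control should prevail, and both sulfone epimers converge on the same quinone methide.

Step 17
Reactants: 34 the bis-dihydrobenzofuran silyl ether from step 16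
Product: 35 5-[(2R,3R,5S,6S)-5-(3,5-dimethoxyphenyl)-4-(hydroxymethyl)-2,6-bis(4-methoxyphenyl)-2,3,5,6-tetrahydrobenzo[1,2-b:5,4-b']difuran-3-yl]-1,3-phenylene bis(4-methylbenzenesulfonate)
Conditions: HF·pyridine, THF/pyridine, 0 °C to rt
Reagents that add atoms: none
Why: Fluoride cleavage of the primary silyl ether; the buffered, non-basic medium leaves the aryl sulfonates alone.

Step 18
Reactants: 35 the benzylic alcohol from step 17
Product: 36 5-[(2R,3R,5S,6S)-5-(3,5-dimethoxyphenyl)-4-formyl-2,6-bis(4-methoxyphenyl)-2,3,5,6-tetrahydrobenzo[1,2-b:5,4-b']difuran-3-yl]-1,3-phenylene bis(4-methylbenzenesulfonate)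
Conditions: Dess–Martin periodinane (1.3 equiv), CH2Cl2, 0 °C to rt
Reagents that add atoms: none
Why: Dess–Martin oxidation of a hindered benzylic alcohol to the aldehyde under near-neutral conditions; no over-oxidation is possible and no stereocentre is alpha to the new carbonyl.

Step 19
Reactants: 36 the aldehyde from step 18; 37 diethyl (4-methoxybenzyl)phosphonate
Product: 38 5-[(2R,3R,5S,6S)-5-(3,5-dimethoxyphenyl)-2,6-bis(4-methoxyphenyl)-4-[(E)-2-(4-methoxyphenyl)ethenyl]-2,3,5,6-tetrahydrobenzo[1,2-b:5,4-b']difuran-3-yl]-1,3-phenylene bis(4-methylbenzenesulfonate)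
Conditions: NaH, THF, 0 °C to rt
Reagents that add atoms: none
Why: Horner–Wadsworth–Emmons olefination with a benzylic phosphonate, expected to give the E-stilbene; the geometry is not critical because both isomers give the same cation in step 20.

Step 20
Reactants: 38 the stilbene from step 19
Product: 40 ring-closed pentamethyl ether bis(4-methylbenzenesulfonate) of the target with Ca (S) and the other four centres unchanged, via benzylic cation 39 (not isolated)
Conditions: MeSO3H (2 equiv), CH2Cl2, -40 to 0 °C
Reagents that add atoms: none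
Why: Protonation at Cb gives the 4-methoxybenzylic cation 39, which is captured by the carbon of ring B ortho to Cf and para to a methoxy group (intramolecular Friedel–Crafts alkylation, seven-membered ring), the known acid-mediated closure of 4-oxygenated stilbenes onto a neighbouring 3,5-dioxygenated aryl group. Ring D, deactivated by two sulfonates, cannot compete, so the otherwise enantiotopic choice between the two resorcinol rings is decided. Ca is set by Cf: ring B is held above ring C, and the anisyl group takes the outward, pseudo-equatorial position rather than pointing over ring C, which corresponds to (S).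

Step 21
Reactants: 40 the ring-closed bis-sulfonate from step 20
Product: 41 pentamethyl ether of the target with ring D as the free 3,5-dihydroxyphenyl group
Conditions: KOH, 1,4-dioxane/H2O, 80 °C, argon
Reagents that add atoms: none
Why: Hydroxide attacks the sulfonyl sulfur and releases the two phenoxides; the alcohol-free medium avoids alkyl sulfonates that could re-alkylate them. Methyl ethers, dihydrofurans and the methine centres are inert to base.

Step 22
Reactants: 41 the pentamethyl ether from step 21
Product: 42 the target CNP0136963.1 with Ca (S), Cc (R), Cd (R), Ce (S), Cf (S)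
Conditions: BBr3 (12 equiv), CH2Cl2, -78 °C to rt; then MeOH, H2O
Reagents that add atoms: none
Why: Lewis-acid cleavage of the five aryl methyl ethers; no alkene remains, so acid-induced stilbene cyclisations are excluded, and low temperature limits ionisation of the Cd–O and Ce–O bonds.

## Compound list

1 | 3,5-dihydroxybenzyl alcohol | OCc1cc(O)cc(O)c1 | starting material
2 | 5-{[(tert-butyldimethylsilyl)oxy]methyl}benzene-1,3-diol | CC(C)(C)[Si](C)(C)OCc1cc(O)cc(O)c1 | intermediate
3 | 3-(benzyloxy)-5-{[(tert-butyldimethylsilyl)oxy]methyl}phenol | CC(C)(C)[Si](C)(C)OCc1cc(O)cc(OCc2ccccc2)c1 | intermediate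
4 | 3,5-dihydroxybenzaldehyde | O=Cc1cc(O)cc(O)c1 | starting material
5 | 5-formyl-1,3-phenylene bis(4-methylbenzenesulfonate) | O=Cc1cc(OS(=O)(=O)c2ccc(C)cc2)cc(OS(=O)(=O)c2ccc(C)cc2)c1 | intermediate
6 | bromomagnesium 3-(benzyloxy)-5-{[(tert-butyldimethylsilyl)oxy]methyl}phenoxide | CC(C)(C)[Si](C)(C)OCc1cc(O[Mg]Br)cc(OCc2ccccc2)c1 | intermediate (not isolated)
7 | racemic 5-{[4-(benzyloxy)-2-{[(tert-butyldimethylsilyl)oxy]methyl}-6-hydroxyphenyl](hydroxy)methyl}-1,3-phenylene bis(4-methylbenzenesulfonate) | CC(C)(C)[Si](C)(C)OCc1cc(OCc2ccccc2)cc(O)c1C(O)c1cc(OS(=O)(=O)c2ccc(C)cc2)cc(OS(=O)(=O)c2ccc(C)cc2)c1 | intermediate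
8 | [4-(benzyloxy)-2-{[(tert-butyldimethylsilyl)oxy]methyl}-6-hydroxyphenyl][3,5-bis(4-methylbenzenesulfonyloxy)phenyl]methylium (ortho-hydroxybenzhydryl cation formed from 7 by loss of water under acid) | CC(C)(C)[Si](C)(C)OCc1cc(OCc2ccccc2)cc(O)c1[CH+]c1cc(OS(=O)(=O)c2ccc(C)cc2)cc(OS(=O)(=O)c2ccc(C)cc2)c1 | intermediate (not isolated)
9 | racemic 5-{[4-(benzyloxy)-2-{[(tert-butyldimethylsilyl)oxy]methyl}-6-hydroxyphenyl](4-methylbenzenesulfonyl)methyl}-1,3-phenylene bis(4-methylbenzenesulfonate) | CC(C)(C)[Si](C)(C)OCc1cc(OCc2ccccc2)cc(O)c1C(c1cc(OS(=O)(=O)c2ccc(C)cc2)cc(OS(=O)(=O)c2ccc(C)cc2)c1)S(=O)(=O)c1ccc(C)cc1 | intermediate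
10 | (2S,5S)-hexane-2,5-diol | C[C@H](O)CC[C@H](C)O | starting material
11 | (2S,5S)-hexane-2,5-diyl dimethanesulfonate | C[C@H](OS(C)(=O)=O)CC[C@H](C)OS(C)(=O)=O | intermediate
12 | (2R,5R)-2,5-dimethylthiolane | C[C@@H]1CC[C@@H](C)S1 | intermediate
13 | 4-methoxybenzyl bromide | COc1ccc(CBr)cc1 | starting material
14 | (2R,5R)-1-(4-methoxybenzyl)-2,5-dimethylthiolan-1-ium bromide | C[C@@H]1CC[C@@H](C)[S+]1Cc1ccc(OC)cc1.[Br-] | intermediate (not isolated)
15 | (2R,5R)-1-(4-methoxybenzyl)-2,5-dimethylthiolan-1-ium tetrafluoroborate | C[C@@H]1CC[C@@H](C)[S+]1Cc1ccc(OC)cc1.F[B-](F)(F)F | intermediate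
16 | 5-{(Z)-[4-(benzyloxy)-2-{[(tert-butyldimethylsilyl)oxy]methyl}-6-oxocyclohexa-2,4-dien-1-ylidene]methyl}-1,3-phenylene bis(4-methylbenzenesulfonate) (ortho-quinone methide) | CC(C)(C)[Si](C)(C)OCC1=CC(OCc2ccccc2)=CC(=O)/C1=C\c1cc(OS(=O)(=O)c2ccc(C)cc2)cc(OS(=O)(=O)c2ccc(C)cc2)c1 | intermediate (not isolated)
17 | [(2R,5R)-2,5-dimethylthiolan-1-ium-1-yl](4-methoxyphenyl)methanide (ylide) | COc1ccc([CH-][S+]2[C@H](C)CC[C@H]2C)cc1 | intermediate (not isolated)
18 | 5-(benzyloxy)-2-{(1R,2S)-1-[3,5-bis(4-methylbenzenesulfonyloxy)phenyl]-2-[(2R,5R)-2,5-dimethylthiolan-1-ium-1-yl]-2-(4-methoxyphenyl)ethyl}-3-{[(tert-butyldimethylsilyl)oxy]methyl}phenolate (betaine) | CC(C)(C)[Si](C)(C)OCc1cc(OCc2ccccc2)cc([O-])c1[C@@H](c1cc(OS(=O)(=O)c2ccc(C)cc2)cc(OS(=O)(=O)c2ccc(C)cc2)c1)[C@@H](c1ccc(OC)cc1)[S+]1[C@H](C)CC[C@H]1C | intermediate (not isolated)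
19 | 5-[(2R,3R)-6-(benzyloxy)-4-{[(tert-butyldimethylsilyl)oxy]methyl}-2-(4-methoxyphenyl)-2,3-dihydro-1-benzofuran-3-yl]-1,3-phenylene bis(4-methylbenzenesulfonate) | CC(C)(C)[Si](C)(C)OCc1cc(OCc2ccccc2)cc2c1[C@@H](c1cc(OS(=O)(=O)c3ccc(C)cc3)cc(OS(=O)(=O)c3ccc(C)cc3)c1)[C@H](c1ccc(OC)cc1)O2 | intermediate
20 | 5-[(2R,3R)-4-{[(tert-butyldimethylsilyl)oxy]methyl}-6-hydroxy-2-(4-methoxyphenyl)-2,3-dihydro-1-benzofuran-3-yl]-1,3-phenylene bis(4-methylbenzenesulfonate) | CC(C)(C)[Si](C)(C)OCc1cc(O)cc2c1[C@@H](c1cc(OS(=O)(=O)c3ccc(C)cc3)cc(OS(=O)(=O)c3ccc(C)cc3)c1)[C@H](c1ccc(OC)cc1)O2 | intermediate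
21 | 3,5-dimethoxybenzaldehyde | COc1cc(C=O)cc(OC)c1 | starting material
22 | bromomagnesium phenoxide of 20 (magnesium on the oxygen at position 6 of the benzofuran) | CC(C)(C)[Si](C)(C)OCc1cc(O[Mg]Br)cc2c1[C@@H](c1cc(OS(=O)(=O)c3ccc(C)cc3)cc(OS(=O)(=O)c3ccc(C)cc3)c1)[C@H](c1ccc(OC)cc1)O2 | intermediate (not isolated)
23 | 5-[(2R,3R)-4-{[(tert-butyldimethylsilyl)oxy]methyl}-5-[(3,5-dimethoxyphenyl)(hydroxy)methyl]-6-hydroxy-2-(4-methoxyphenyl)-2,3-dihydro-1-benzofuran-3-yl]-1,3-phenylene bis(4-methylbenzenesulfonate), both carbinol epimers | CC(C)(C)[Si](C)(C)OCc1c(C(O)c2cc(OC)cc(OC)c2)c(O)cc2c1[C@@H](c1cc(OS(=O)(=O)c3ccc(C)cc3)cc(OS(=O)(=O)c3ccc(C)cc3)c1)[C@H](c1ccc(OC)cc1)O2 | intermediate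
24 | {(2R,3R)-3-[3,5-bis(4-methylbenzenesulfonyloxy)phenyl]-4-{[(tert-butyldimethylsilyl)oxy]methyl}-6-hydroxy-2-(4-methoxyphenyl)-2,3-dihydro-1-benzofuran-5-yl}(3,5-dimethoxyphenyl)methylium (ortho-hydroxybenzhydryl cation formed from 23 by loss of water under acid) | CC(C)(C)[Si](C)(C)OCc1c([CH+]c2cc(OC)cc(OC)c2)c(O)cc2c1[C@@H](c1cc(OS(=O)(=O)c3ccc(C)cc3)cc(OS(=O)(=O)c3ccc(C)cc3)c1)[C@H](c1ccc(OC)cc1)O2 | intermediate (not isolated)
25 | 5-[(2R,3R)-4-{[(tert-butyldimethylsilyl)oxy]methyl}-5-[(3,5-dimethoxyphenyl)(4-methylbenzenesulfonyl)methyl]-6-hydroxy-2-(4-methoxyphenyl)-2,3-dihydro-1-benzofuran-3-yl]-1,3-phenylene bis(4-methylbenzenesulfonate), both epimers | CC(C)(C)[Si](C)(C)OCc1c(C(c2cc(OC)cc(OC)c2)S(=O)(=O)c2ccc(C)cc2)c(O)cc2c1[C@@H](c1cc(OS(=O)(=O)c3ccc(C)cc3)cc(OS(=O)(=O)c3ccc(C)cc3)c1)[C@H](c1ccc(OC)cc1)O2 | intermediate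
26 | (2R,5R)-hexane-2,5-diol | C[C@@H](O)CC[C@@H](C)O | starting material
27 | (2R,5R)-hexane-2,5-diyl dimethanesulfonate | C[C@@H](OS(C)(=O)=O)CC[C@@H](C)OS(C)(=O)=O | intermediate
28 | (2S,5S)-2,5-dimethylthiolane | C[C@H]1CC[C@H](C)S1 | intermediate
29 | (2S,5S)-1-(4-methoxybenzyl)-2,5-dimethylthiolan-1-ium bromide | C[C@H]1CC[C@H](C)[S+]1Cc1ccc(OC)cc1.[Br-] | intermediate (not isolated)
30 | (2S,5S)-1-(4-methoxybenzyl)-2,5-dimethylthiolan-1-ium tetrafluoroborate | C[C@H]1CC[C@H](C)[S+]1Cc1ccc(OC)cc1.F[B-](F)(F)F | intermediate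
31 | 5-[(2R,3R,5Z)-4-{[(tert-butyldimethylsilyl)oxy]methyl}-5-(3,5-dimethoxybenzylidene)-2-(4-methoxyphenyl)-6-oxo-2,3,5,6-tetrahydro-1-benzofuran-3-yl]-1,3-phenylene bis(4-methylbenzenesulfonate) (ortho-quinone methide) | CC(C)(C)[Si](C)(C)OCC1=C2[C@@H](c3cc(OS(=O)(=O)c4ccc(C)cc4)cc(OS(=O)(=O)c4ccc(C)cc4)c3)[C@H](c3ccc(OC)cc3)OC2=CC(=O)/C1=C\c1cc(OC)cc(OC)c1 | intermediate (not isolated)
32 | [(2S,5S)-2,5-dimethylthiolan-1-ium-1-yl](4-methoxyphenyl)methanide (ylide) | COc1ccc([CH-][S+]2[C@@H](C)CC[C@@H]2C)cc1 | intermediate (not isolated)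
33 | (2R,3R)-3-[3,5-bis(4-methylbenzenesulfonyloxy)phenyl]-4-{[(tert-butyldimethylsilyl)oxy]methyl}-5-{(1S,2R)-1-(3,5-dimethoxyphenyl)-2-[(2S,5S)-2,5-dimethylthiolan-1-ium-1-yl]-2-(4-methoxyphenyl)ethyl}-2-(4-methoxyphenyl)-2,3-dihydro-1-benzofuran-6-olate (betaine) | CC(C)(C)[Si](C)(C)OCc1c([C@H](c2cc(OC)cc(OC)c2)[C@H](c2ccc(OC)cc2)[S+]2[C@@H](C)CC[C@@H]2C)c([O-])cc2c1[C@@H](c1cc(OS(=O)(=O)c3ccc(C)cc3)cc(OS(=O)(=O)c3ccc(C)cc3)c1)[C@H](c1ccc(OC)cc1)O2 | intermediate (not isolated)
34 | 5-[(2R,3R,5S,6S)-4-{[(tert-butyldimethylsilyl)oxy]methyl}-5-(3,5-dimethoxyphenyl)-2,6-bis(4-methoxyphenyl)-2,3,5,6-tetrahydrobenzo[1,2-b:5,4-b']difuran-3-yl]-1,3-phenylene bis(4-methylbenzenesulfonate) | CC(C)(C)[Si](C)(C)OCc1c2c(cc3c1[C@@H](c1cc(OS(=O)(=O)c4ccc(C)cc4)cc(OS(=O)(=O)c4ccc(C)cc4)c1)[C@H](c1ccc(OC)cc1)O3)O[C@H](c1ccc(OC)cc1)[C@H]2c1cc(OC)cc(OC)c1 | intermediate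
35 | 5-[(2R,3R,5S,6S)-5-(3,5-dimethoxyphenyl)-4-(hydroxymethyl)-2,6-bis(4-methoxyphenyl)-2,3,5,6-tetrahydrobenzo[1,2-b:5,4-b']difuran-3-yl]-1,3-phenylene bis(4-methylbenzenesulfonate) | OCc1c2c(cc3c1[C@@H](c1cc(OS(=O)(=O)c4ccc(C)cc4)cc(OS(=O)(=O)c4ccc(C)cc4)c1)[C@H](c1ccc(OC)cc1)O3)O[C@H](c1ccc(OC)cc1)[C@H]2c1cc(OC)cc(OC)c1 | intermediate
36 | 5-[(2R,3R,5S,6S)-5-(3,5-dimethoxyphenyl)-4-formyl-2,6-bis(4-methoxyphenyl)-2,3,5,6-tetrahydrobenzo[1,2-b:5,4-b']difuran-3-yl]-1,3-phenylene bis(4-methylbenzenesulfonate) | O=Cc1c2c(cc3c1[C@@H](c1cc(OS(=O)(=O)c4ccc(C)cc4)cc(OS(=O)(=O)c4ccc(C)cc4)c1)[C@H](c1ccc(OC)cc1)O3)O[C@H](c1ccc(OC)cc1)[C@H]2c1cc(OC)cc(OC)c1 | intermediate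
37 | diethyl (4-methoxybenzyl)phosphonate | CCOP(=O)(Cc1ccc(OC)cc1)OCC | starting material
38 | 5-[(2R,3R,5S,6S)-5-(3,5-dimethoxyphenyl)-2,6-bis(4-methoxyphenyl)-4-[(E)-2-(4-methoxyphenyl)ethenyl]-2,3,5,6-tetrahydrobenzo[1,2-b:5,4-b']difuran-3-yl]-1,3-phenylene bis(4-methylbenzenesulfonate) | COc1ccc(/C=C/c2c3c(cc4c2[C@@H](c2cc(OS(=O)(=O)c5ccc(C)cc5)cc(OS(=O)(=O)c5ccc(C)cc5)c2)[C@H](c2ccc(OC)cc2)O4)O[C@H](c2ccc(OC)cc2)[C@H]3c2cc(OC)cc(OC)c2)cc1 | intermediate
39 | 1-(4-methoxyphenyl)-2-(ring C of 38)ethylium: the cation at Ca formed by protonation of 38 at Cb | COc1ccc([CH+]Cc2c3c(cc4c2[C@@H](c2cc(OS(=O)(=O)c5ccc(C)cc5)cc(OS(=O)(=O)c5ccc(C)cc5)c2)[C@H](c2ccc(OC)cc2)O4)O[C@H](c2ccc(OC)cc2)[C@H]3c2cc(OC)cc(OC)c2)cc1 | intermediate (not isolated)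
40 | pentamethyl ether bis(4-methylbenzenesulfonate) of the target: methyl ethers on ring B and on rings E, F and G, sulfonates on ring D; Ca (S), Cc (R), Cd (R), Ce (S), Cf (S) | COc1ccc([C@@H]2Cc3c4c(cc5c3[C@@H](c3cc(OS(=O)(=O)c6ccc(C)cc6)cc(OS(=O)(=O)c6ccc(C)cc6)c3)[C@H](c3ccc(OC)cc3)O5)O[C@H](c3ccc(OC)cc3)[C@H]4c3cc(OC)cc(OC)c32)cc1 | intermediate
41 | pentamethyl ether of the target with ring D as free 3,5-dihydroxyphenyl; same configuration | COc1ccc([C@@H]2Cc3c4c(cc5c3[C@@H](c3cc(O)cc(O)c3)[C@H](c3ccc(OC)cc3)O5)O[C@H](c3ccc(OC)cc3)[C@H]4c3cc(OC)cc(OC)c32)cc1 | intermediate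
42 | CNP0136963.1, the heptaphenol with Ca (S), Cc (R), Cd (R), Ce (S), Cf (S) | Oc1ccc([C@@H]2Cc3c4c(cc5c3[C@@H](c3cc(O)cc(O)c3)[C@H](c3ccc(O)cc3)O5)O[C@H](c3ccc(O)cc3)[C@H]4c3cc(O)cc(O)c32)cc1 | target

## Step count and least certain steps

Total: 22 steps. Longest linear sequence: 15 steps (1, 2, 4, 5, 9, 10, 11, 12, 16, 17, 18, 19, 20, 21, 22).

**Step 9 (key step).** The most likely failure is loss of enantiomeric purity together with O-alkylation. The 4-methoxybenzyl ylide is the least stabilised of the benzyl series and its salt the most labile, so transfer of the benzyl group to phenoxide oxygen and incomplete discrimination of the ylide faces can both occur. Step 16 shares this risk. The fallback sets out from 9 and returns at 19: annulation of 9 with the achiral 1-(4-methoxybenzyl)thiolan-1-ium tetrafluoroborate F1 (from tetrahydrothiophene, 13 and NaBF4) under the same carbonate conditions should give the racemic trans-dihydrobenzofuran F2, whose trans selectivity does not depend on a chiral sulfide. The enantiomers are then separated by preparative chromatography on a chiral stationary phase, which gives 19.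

**Step 5 (and likewise step 12).** The most likely failure is capture of the benzhydryl cation 8 by the neighbouring silyloxymethyl oxygen, with loss of the silyl group and formation of a five-membered cyclic ether, in competition with sulfinate. The fallback sets out from 7 and returns at 19, avoiding cations altogether. Selective carbonate formation on the phenol (Boc2O, iPr2NEt, cat. DMAP, 0 °C) should give the aryl tert-butyl carbonate F3. Under the base of step 9 (Cs2CO3, or KOtBu if carbonate is too weak) the carbonate group shifts to the benzylic oxygen and is expelled by the phenoxide, which generates 16 in the presence of 17.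

**Step 11.** The most likely failure is incomplete or misdirected hydroxyalkylation: position 2 is flanked by the silyloxymethyl arm, attack between the two oxygens at position 4 may compete, and the product may react further with a second phenoxide. Step 4 relies on the same selectivity on a less crowded ring. The fallback sets out from 20 and returns at 23: ortho-formylation with the small electrophile (MgCl2, Et3N, paraformaldehyde, MeCN, reflux) should give the salicylaldehyde F4. Addition of commercial 3,5-dimethoxyphenylmagnesium bromide (2.2 equiv, THF, -78 to -20 °C, at which aryl sulfonates are not attacked) then gives 23.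

**Step 20.** The most likely failure is competing ionisation of the Cd–O and Ce–O benzylic ether bonds under the acid needed to protonate the stilbene, leading to ring opening, epimerisation or other cyclisation modes; facial leakage at Ca is the second concern. The fallback sets out from 35 and returns at 40, reaching cation 39 by ionising an alcohol under much milder conditions. CBr4/PPh3 should give the benzylic bromide F5. Zinc insertion (Zn, LiCl, THF) and addition to 4-methoxybenzaldehyde in the presence of MgCl2 should give the homobenzylic alcohol F6 as a mixture of epimers. BF3·OEt2 at -78 °C then ionises F6 to 39, which closes to 40.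

**Step 22.** The most likely failure is Lewis-acid opening or epimerisation of the dihydrobenzofurans during the five-fold demethylation. The fallback sets out from 40 and returns at 42 without passing through 41 and makes no new compound (F0): excess NaSEt in DMF at 120–140 °C under argon removes the methyl groups by SN2 attack at carbon and the sulfonates by attack at sulfur, so no Lewis acid is used.

## Further compounds

F1 | step 9 | 1-(4-methoxybenzyl)thiolan-1-ium tetrafluoroborate | COc1ccc(C[S+]2CCCC2)cc1.F[B-](F)(F)F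
F2 | step 9 | racemic trans-5-[6-(benzyloxy)-4-{[(tert-butyldimethylsilyl)oxy]methyl}-2-(4-methoxyphenyl)-2,3-dihydro-1-benzofuran-3-yl]-1,3-phenylene bis(4-methylbenzenesulfonate) (both enantiomers) | CC(C)(C)[Si](C)(C)OCc1cc(OCc2ccccc2)cc2c1[C@@H](c1cc(OS(=O)(=O)c3ccc(C)cc3)cc(OS(=O)(=O)c3ccc(C)cc3)c1)[C@H](c1ccc(OC)cc1)O2.CC(C)(C)[Si](C)(C)OCc1cc(OCc2ccccc2)cc2c1[C@H](c1cc(OS(=O)(=O)c3ccc(C)cc3)cc(OS(=O)(=O)c3ccc(C)cc3)c1)[C@@H](c1ccc(OC)cc1)O2
F3 | step 5 | racemic 5-{[4-(benzyloxy)-2-[(tert-butoxycarbonyl)oxy]-6-{[(tert-butyldimethylsilyl)oxy]methyl}phenyl](hydroxy)methyl}-1,3-phenylene bis(4-methylbenzenesulfonate) | CC(C)(C)[Si](C)(C)OCc1cc(OCc2ccccc2)cc(OC(=O)OC(C)(C)C)c1C(O)c1cc(OS(=O)(=O)c2ccc(C)cc2)cc(OS(=O)(=O)c2ccc(C)cc2)c1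
F4 | step 11 | 5-[(2R,3R)-4-{[(tert-butyldimethylsilyl)oxy]methyl}-5-formyl-6-hydroxy-2-(4-methoxyphenyl)-2,3-dihydro-1-benzofuran-3-yl]-1,3-phenylene bis(4-methylbenzenesulfonate) | CC(C)(C)[Si](C)(C)OCc1c(C=O)c(O)cc2c1[C@@H](c1cc(OS(=O)(=O)c3ccc(C)cc3)cc(OS(=O)(=O)c3ccc(C)cc3)c1)[C@H](c1ccc(OC)cc1)O2
F5 | step 20 | 5-[(2R,3R,5S,6S)-4-(bromomethyl)-5-(3,5-dimethoxyphenyl)-2,6-bis(4-methoxyphenyl)-2,3,5,6-tetrahydrobenzo[1,2-b:5,4-b']difuran-3-yl]-1,3-phenylene bis(4-methylbenzenesulfonate) | BrCc1c2c(cc3c1[C@@H](c1cc(OS(=O)(=O)c4ccc(C)cc4)cc(OS(=O)(=O)c4ccc(C)cc4)c1)[C@H](c1ccc(OC)cc1)O3)O[C@H](c1ccc(OC)cc1)[C@H]2c1cc(OC)cc(OC)c1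
F6 | step 20 | 5-[(2R,3R,5S,6S)-5-(3,5-dimethoxyphenyl)-4-[2-hydroxy-2-(4-methoxyphenyl)ethyl]-2,6-bis(4-methoxyphenyl)-2,3,5,6-tetrahydrobenzo[1,2-b:5,4-b']difuran-3-yl]-1,3-phenylene bis(4-methylbenzenesulfonate), both carbinol epimers | COc1ccc(C(O)Cc2c3c(cc4c2[C@@H](c2cc(OS(=O)(=O)c5ccc(C)cc5)cc(OS(=O)(=O)c5ccc(C)cc5)c2)[C@H](c2ccc(OC)cc2)O4)O[C@H](c2ccc(OC)cc2)[C@H]3c2cc(OC)cc(OC)c2)cc1
F0 | step 22 | none | none
A1 | alternative 1 | permethylated dibenzosuberene with the Ca=Cb double bond and both dihydrobenzofurans in place | COc1ccc(C2=Cc3c4c(cc5c3[C@@H](c3cc(OC)cc(OC)c3)[C@H](c3ccc(OC)cc3)O5)O[C@H](c3ccc(OC)cc3)[C@H]4c3cc(OC)cc(OC)c32)cc1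
A2 | alternative 1 | eight-membered dibenzo-fused cyclic sulfone (Ca–SO2–Cb), permethylated, epimers at Ca | COc1ccc(C2S(=O)(=O)Cc3c4c(cc5c3[C@@H](c3cc(OC)cc(OC)c3)[C@H](c3ccc(OC)cc3)O5)O[C@H](c3ccc(OC)cc3)[C@H]4c3cc(OC)cc(OC)c32)cc1
A3 | alternative 2 | cyclohexane-1,3-dione precursor of ring B fused on the seven-membered ring (two transient sp3 centres unassigned) | COc1ccc([C@@H]2Cc3c4c(cc5c3[C@@H](c3cc(OC)cc(OC)c3)[C@H](c3ccc(OC)cc3)O5)O[C@H](c3ccc(OC)cc3)[C@H]4C3CC(=O)CC(=O)C32)cc1
A4 | alternative 2 | keto acrylate with a 2-oxopropyl arm on Ca and a methyl (E)-acrylate on Cf | COc1ccc([C@@H](CC(C)=O)Cc2c3c(cc4c2[C@@H](c2cc(OC)cc(OC)c2)[C@H](c2ccc(OC)cc2)O4)O[C@H](c2ccc(OC)cc2)[C@H]3/C=C/C(=O)OC)cc1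
A5 | alternative 3 | methyl trans-(2R,3R)-6-benzyloxy-2-(4-methoxyphenyl)-4-(triflyloxy)-2,3-dihydrobenzofuran-3-carboxylate | COC(=O)[C@H]1[C@H](c2ccc(OC)cc2)Oc2cc(OCc3ccccc3)cc(OS(=O)(=O)C(F)(F)F)c21
A6 | alternative 3 | (2R)-7-(benzyloxy)-2-(4-methoxyphenyl)-4-oxochroman-5-yl trifluoromethanesulfonate | O=C1C[C@H](c2ccc(OC)cc2)Oc2cc(OCc3ccccc3)cc(OS(=O)(=O)C(F)(F)F)c21
A7 | alternative 3 | (2S)-naringenin | O=C1C[C@@H](c2ccc(O)cc2)Oc2cc(O)cc(O)c21
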